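**Retrosynthetic overview**
1. Target 33 ⇐ 32 (O-deprotection) ⇐ 28 + 30 (C3 aroylation) ⇐ 26 (bridgehead C1 prenylation); all three decorations follow the bicycle.
2. 26 ⇐ 22 by oxidation-level changes only (C8–CH2OH → CH3, C2–H2 → C=O).
3. Key disconnection: the C1–C8 bond of 22 ⇐ group-selective, invertive epoxide-opening cyclisation of the ring-symmetric bis(enol ether) 19, which sets C1, C5 and C8 in one step.
4. 19 ⇐ 1,5-dimethoxycyclohexa-1,4-diene 15, alkylated twice at C6 with two lavandulol-derived iodides of opposite configuration: 9 from (S)-lavandulol and 14 from (R)-lavandulol (allylic prenylation, then directed epoxidation).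
5. Ring order: ring A (C1–C5 and C9, from 15) is present from the start; ring B (C5, C6, C7, C8, C1, C9) closes in step 10.

Assumption: (R)-(−)-lavandulol (the natural enantiomer) and 3,4-diacetoxybenzoic acid are bought, and the target is handled as the enol tautomer written in the given SMILES.

Notation: prenyl = 3-methylbut-2-en-1-yl; homoprenyl = 4-methylpent-3-en-1-yl; Lav = (2R)-5-methyl-2-(prop-1-en-2-yl)hex-4-en-1-yl, the skeleton of (S)-lavandulol (the descriptor changes from S to R only through CIP ranking once O or I is replaced by carbon). Core numbering: C1 prenyl bridgehead, C2–C4 enolised 1,3-diketone, C5 Lav bridgehead, C6 CH2, C7 CH(prenyl), C8 C(CH3)(homoprenyl), C9 bridging C=O.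

**Step 1**
Reactants: 1 (S)-4-benzyl-1,3-oxazolidin-2-one; 2 3-methylbut-2-enoyl chloride
Product: 4 (S)-4-benzyl-3-(3-methylbut-2-enoyl)-1,3-oxazolidin-2-one, via lithium salt 3 (not isolated)
Conditions: n-BuLi, THF, −78 °C; then 2, −78 → 0 °C
Reagents that add atoms: none
Why: N-acylation of the lithiated Evans oxazolidinone by the acid chloride (standard imide formation), with no stereocentre touched.

**Step 2**
Reactants: 4 (S)-4-benzyl-3-(3-methylbut-2-enoyl)-1,3-oxazolidin-2-one; 5 prenyl bromide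
Product: 7 (4S)-4-benzyl-3-[(2S)-5-methyl-2-(prop-1-en-2-yl)hex-4-enoyl]-1,3-oxazolidin-2-one, via sodium dienolate 6 (not isolated)
Conditions: NaN(SiMe3)2, THF, −78 °C; then 5, −78 → −40 °C
Reagents that add atoms: none
Why: Evans asymmetric alkylation in its deconjugative form: γ-deprotonation gives the chelated (Z)-dienolate, which is alkylated at Cα on the face opposite the benzyl group, so the new centre is (S) and the double bond ends as the isopropenyl group.

**Step 3**
Reactants: 7 (4S)-4-benzyl-3-[(2S)-5-methyl-2-(prop-1-en-2-yl)hex-4-enoyl]-1,3-oxazolidin-2-one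
Product: 8 (S)-lavandulol [(2S)-5-methyl-2-(prop-1-en-2-yl)hex-4-en-1-ol]
Conditions: LiBH4, H2O (1 equiv), Et2O, 0 °C
Reagents that add atoms: none
Why: Reductive cleavage of the imide to the primary alcohol (auxiliary removal) leaves the α-stereocentre and both alkenes untouched and returns the oxazolidinone.

**Step 4**
Reactants: 8 (S)-lavandulol
Product: 9 (S)-lavandulyl iodide [(2S)-1-iodo-5-methyl-2-(prop-1-en-2-yl)hex-4-ene]
Conditions: [I][I] (iodine), PPh3, imidazole, CH2Cl2, 0 °C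
Reagents that add atoms: iodine, [I][I]
Why: Appel-type iodination of the primary alcohol (PPh3/iodine/imidazole) occurs at CH2 only, so the adjacent stereocentre is not involved.

**Step 5**
Reactants: 10 (R)-lavandulol [(2R)-5-methyl-2-(prop-1-en-2-yl)hex-4-en-1-ol]; 5 prenyl bromide
Product: 12 (2R)-5-methyl-2-(6-methylhepta-1,5-dien-2-yl)hex-4-en-1-ol, via dilithio lavandulol 11 (not isolated)
Conditions: n-BuLi (2.2 equiv), TMEDA, Et2O/hexane, 0 °C → rt; then 5, −78 → 0 °C; H2O
Reagents that add atoms: none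
Why: Alkoxide-directed allylic lithiation of the isopropenyl methyl group (the dianion chemistry of 3-methylbut-3-en-1-ol) followed by SN2 coupling of the symmetric 2-substituted allyl anion with prenyl bromide; the stereocentre lies outside the allyl system and stays (R).

**Step 6**
Reactants: 12 (2R)-5-methyl-2-(6-methylhepta-1,5-dien-2-yl)hex-4-en-1-ol
Product: 13 (2S)-5-methyl-2-[(2R)-2-(4-methylpent-3-en-1-yl)oxiran-2-yl]hex-4-en-1-ol
Conditions: VO(acac)2 (5 mol%), t-BuOOH, CH2Cl2, 0 °C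
Reagents that add atoms: tert-butyl hydroperoxide, CC(C)(C)OO
Why: Hydroxyl-directed vanadium-catalysed epoxidation of a homoallylic alcohol: the bound peroxide should reach the proximal 1,1-disubstituted alkene faster than the bishomoallylic prenyl alkene, and it is delivered from the CH2O side of the conformer in which C2–H eclipses the alkene's homoprenyl substituent (A(1,2) strain), giving the (R)-oxirane.

**Step 7**
Reactants: 13 (2S)-5-methyl-2-[(2R)-2-(4-methylpent-3-en-1-yl)oxiran-2-yl]hex-4-en-1-ol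
Product: 14 (2R)-2-[(2R)-1-iodo-5-methylhex-4-en-2-yl]-2-(4-methylpent-3-en-1-yl)oxirane
Conditions: [I][I] (iodine), PPh3, imidazole, THF, 0 °C
Reagents that add atoms: iodine, [I][I]
Why: Appel-type iodination of the primary alcohol under imidazole buffering, which the 2,2-disubstituted epoxide tolerates; no stereocentre is touched.

**Step 8**
Reactants: 15 1,5-dimethoxycyclohexa-1,4-diene; 9 (S)-lavandulyl iodide
Product: 17 6-Lav-1,5-dimethoxycyclohexa-1,4-diene, via 6-lithio diene 16 (not isolated)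
Conditions: t-BuLi, THF, −78 °C; then 9, −78 → −20 °C
Reagents that add atoms: none
Why: Deprotonation of the doubly allylic C6–H flanked by both enol ethers gives a pentadienyl-type carbanion that undergoes SN2 alkylation at C6 with the primary iodide.

**Step 9**
Reactants: 17 6-Lav-1,5-dimethoxycyclohexa-1,4-diene; 14 (2R)-2-[(2R)-1-iodo-5-methylhex-4-en-2-yl]-2-(4-methylpent-3-en-1-yl)oxirane
Product: 19 6-Lav-6-{(2S)-5-methyl-2-[(2R)-2-(4-methylpent-3-en-1-yl)oxiran-2-yl]hex-4-en-1-yl}-1,5-dimethoxycyclohexa-1,4-diene, via 6-lithio derivative 18 (not isolated)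
Conditions: t-BuLi, THF/HMPA, −78 °C; then 14, −78 → 0 °C
Reagents that add atoms: none
Why: A second lithiation and SN2 alkylation at the same carbon builds the quaternary centre (future C5); the ring stays mirror-symmetric, so no new stereocentre arises and the two arms of opposite configuration sit on one carbon.

**Step 10**
Reactants: 19 6-Lav-6-{(2S)-5-methyl-2-[(2R)-2-(4-methylpent-3-en-1-yl)oxiran-2-yl]hex-4-en-1-yl}-1,5-dimethoxycyclohexa-1,4-diene
Product: 22 8-(hydroxymethyl)-4-methoxy-8-homoprenyl-7-prenyl-5-Lav-bicyclo[3.3.1]non-3-en-9-one, via O-methyl oxocarbenium triflate 20 (not isolated), via trimethylsilyl ether 21 (not isolated)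
Conditions: TMSOTf (1.2 equiv), 2,6-lutidine, CH2Cl2, −78 °C; then K2CO3, MeOH, 0 °C
Reagents that add atoms: none
Why: Proposed new method: Lewis-acid activation of the epoxide lets one of the two diastereotopic enol ethers attack the tertiary epoxide carbon in a 6-exo, chair-like transition state with the C7 prenyl group equatorial (attack by the other enol ether would force that group axial over ring A), with inversion at C8, so C8 and, by group selection, C1 and C5 are fixed together, after which lutidine demethylates the oxocarbenium ion to the C9 ketone and K2CO3/MeOH cleaves the silyl ether; the closest known reaction types are the Lewis-acid epoxide-opening cascade cyclisation of 6,6-dialkyl-1,5-dimethoxycyclohexa-1,4-dienes and epoxide-initiated cation–olefin cyclisation.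

**Step 11**
Reactants: 22 8-(hydroxymethyl)-4-methoxy-8-homoprenyl-7-prenyl-5-Lav-bicyclo[3.3.1]non-3-en-9-one
Product: 23 8-formyl-4-methoxy-8-homoprenyl-7-prenyl-5-Lav-bicyclo[3.3.1]non-3-en-9-one
Conditions: Dess–Martin periodinane, pyridine, CH2Cl2, 0 °C → rt
Reagents that add atoms: none
Why: Dess–Martin oxidation of the neopentyl primary alcohol to a non-enolisable aldehyde, with pyridine buffering to spare the acid-labile enol ether.

**Step 12**
Reactants: 23 8-formyl-4-methoxy-8-homoprenyl-7-prenyl-5-Lav-bicyclo[3.3.1]non-3-en-9-one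
Product: 25 4-methoxy-8-methyl-8-homoprenyl-7-prenyl-5-Lav-bicyclo[3.3.1]non-3-en-9-one, via N-silyl hydrazone 24 (not isolated)
Conditions: 1,2-bis(tert-butyldimethylsilyl)hydrazine (1.05 equiv), Sc(OTf)3 (1 mol%), CH2Cl2, 0 → 23 °C; then KOtBu (cat.), t-BuOH, DMSO, 23 °C
Reagents that add atoms: none
Why: Wolff–Kishner reduction in its low-temperature N-silyl hydrazone form: the aldehyde condenses much faster than the flanked C9 ketone, and base-induced loss of N2 gives the C8 methyl group by an anionic, non-radical path, so no cyclisation onto the neighbouring alkenes occurs and C8 is unchanged.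

**Step 13**
Reactants: 25 4-methoxy-8-methyl-8-homoprenyl-7-prenyl-5-Lav-bicyclo[3.3.1]non-3-en-9-one
Product: 26 4-methoxy-8-methyl-8-homoprenyl-7-prenyl-5-Lav-bicyclo[3.3.1]non-3-ene-2,9-dione
Conditions: Rh2(cap)4 (dirhodium tetracaprolactamate, 1 mol%), t-BuOOH (5 equiv), K2CO3 (0.5 equiv), CH2Cl2, rt
Reagents that add atoms: tert-butyl hydroperoxide, CC(C)(C)OO
Why: Allylic C–H oxidation by tert-butylperoxyl radicals at C2, the only CH2 activated by the enol ether, turns the enol ether into the vinylogous ester, the same kind of oxidation used on closely related bicyclic enol ethers.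

**Step 14**
Reactants: 26 4-methoxy-8-methyl-8-homoprenyl-7-prenyl-5-Lav-bicyclo[3.3.1]non-3-ene-2,9-dione; 5 prenyl bromide
Product: 28 4-methoxy-8-methyl-8-homoprenyl-1,7-diprenyl-5-Lav-bicyclo[3.3.1]non-3-ene-2,9-dione, via bridgehead lithium derivative 27 (not isolated)
Conditions: LiN(iPr)2, THF, −78 °C; then 5, −78 → −40 °C
Reagents that add atoms: none
Why: Bridgehead deprotonation at C1 (flanked by the C2 and C9 carbonyls) and SN2 alkylation with prenyl bromide, as known for bicyclo[3.3.1]nonane-2,9-dione vinylogous esters; the bridgehead cannot invert, so its configuration is retained.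

**Step 15**
Reactants: 29 3,4-diacetoxybenzoic acid
Product: 30 3,4-diacetoxybenzoyl chloride
Conditions: (COCl)2, DMF (cat.), CH2Cl2, 0 °C → rt
Reagents that add atoms: oxalyl chloride, O=C(Cl)C(Cl)=O
Why: Acid chloride formation with oxalyl chloride under Vilsmeier-type catalysis; the aryl acetates are untouched.

**Step 16**
Reactants: 28 4-methoxy-8-methyl-8-homoprenyl-1,7-diprenyl-5-Lav-bicyclo[3.3.1]non-3-ene-2,9-dione; 30 3,4-diacetoxybenzoyl chloride
Product: 32 3-(3,4-diacetoxybenzoyl)-4-methoxy-8-methyl-8-homoprenyl-1,7-diprenyl-5-Lav-bicyclo[3.3.1]non-3-ene-2,9-dione, via 3-lithio derivative 31 (not isolated)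
Conditions: lithium 2,2,6,6-tetramethylpiperidide, THF, −78 °C; then 30, −78 °C
Reagents that add atoms: none
Why: Vinylic deprotonation at C3 of the β-methoxy enone by the hindered amide base and C-acylation of the vinyllithium by the acid chloride (known for type B PPAP methyl ethers), which outpaces attack on the acetates at −78 °C; no stereocentre is involved.

**Step 17**
Reactants: 32 3-(3,4-diacetoxybenzoyl)-4-methoxy-8-methyl-8-homoprenyl-1,7-diprenyl-5-Lav-bicyclo[3.3.1]non-3-ene-2,9-dione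
Product: 33 target (1R,5R,7S,8S)-3-(3,4-dihydroxybenzoyl)-4-hydroxy-8-methyl-8-homoprenyl-1,7-diprenyl-5-Lav-bicyclo[3.3.1]non-3-ene-2,9-dione
Conditions: LiOH, dioxane/H2O, 80 °C, argon; then aq. HCl
Reagents that add atoms: lithium hydroxide, [Li+].[OH-]
Why: Saponification of both aryl acetates and addition–elimination cleavage of the vinylogous methyl ester by hydroxide give the enolised β-triketone after acidification, with no stereocentre touched.

**Compound list**
1 | (S)-4-benzyl-1,3-oxazolidin-2-one | O=C1OC[C@H](Cc2ccccc2)N1 | starting material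
2 | 3-methylbut-2-enoyl chloride | CC(C)=CC(Cl)=O | starting material
3 | N-lithio-(S)-4-benzyl-1,3-oxazolidin-2-one | [Li+].O=C1OC[C@H](Cc2ccccc2)[N-]1 | intermediate
4 | (S)-4-benzyl-3-(3-methylbut-2-enoyl)-1,3-oxazolidin-2-one | CC(C)=CC(=O)N1[C@@H](Cc2ccccc2)COC1=O | intermediate
5 | prenyl bromide (1-bromo-3-methylbut-2-ene) | CC(C)=CCBr | starting material
6 | sodium (Z)-dienolate of 4 | [Na+].[O-]/C(=C\C(C)=C)N1[C@@H](Cc2ccccc2)COC1=O | intermediate
7 | (4S)-4-benzyl-3-[(2S)-5-methyl-2-(prop-1-en-2-yl)hex-4-enoyl]-1,3-oxazolidin-2-one | O=C([C@@H](CC=C(C)C)C(C)=C)N1[C@@H](Cc2ccccc2)COC1=O | intermediate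
8 | (S)-lavandulol, (2S)-5-methyl-2-(prop-1-en-2-yl)hex-4-en-1-ol | OC[C@@H](CC=C(C)C)C(C)=C | intermediate
9 | (S)-lavandulyl iodide, (2S)-1-iodo-5-methyl-2-(prop-1-en-2-yl)hex-4-ene | IC[C@@H](CC=C(C)C)C(C)=C | intermediate
10 | (R)-lavandulol, (2R)-5-methyl-2-(prop-1-en-2-yl)hex-4-en-1-ol | OC[C@H](CC=C(C)C)C(C)=C | starting material
11 | dilithio (R)-lavandulol (lithium alkoxide plus allyllithium at the former isopropenyl methyl) | [Li+].[Li+].[O-]C[C@H](CC=C(C)C)C(=C)[CH2-] | intermediate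
12 | (2R)-5-methyl-2-(6-methylhepta-1,5-dien-2-yl)hex-4-en-1-ol | OC[C@H](CC=C(C)C)C(=C)CCC=C(C)C | intermediate
13 | (2S)-5-methyl-2-[(2R)-2-(4-methylpent-3-en-1-yl)oxiran-2-yl]hex-4-en-1-ol | OC[C@H](CC=C(C)C)[C@@]1(CO1)CCC=C(C)C | intermediate
14 | (2R)-2-[(2R)-1-iodo-5-methylhex-4-en-2-yl]-2-(4-methylpent-3-en-1-yl)oxirane | IC[C@H](CC=C(C)C)[C@@]1(CO1)CCC=C(C)C | intermediate
15 | 1,5-dimethoxycyclohexa-1,4-diene | COC1=CCC=C(OC)C1 | starting material
16 | 6-lithio-1,5-dimethoxycyclohexa-1,4-diene | [Li+].COC1=CCC=C(OC)[CH-]1 | intermediate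
17 | 6-Lav-1,5-dimethoxycyclohexa-1,4-diene | COC1=CCC=C(OC)C1C[C@@H](CC=C(C)C)C(C)=C | intermediate
18 | 6-lithio derivative of 17 | [Li+].COC1=CCC=C(OC)[C-]1C[C@@H](CC=C(C)C)C(C)=C | intermediate
19 | 6-Lav-6-{(2S)-5-methyl-2-[(2R)-2-(4-methylpent-3-en-1-yl)oxiran-2-yl]hex-4-en-1-yl}-1,5-dimethoxycyclohexa-1,4-diene (ring carbon 6 not stereogenic) | COC1=CCC=C(OC)C1(C[C@@H](CC=C(C)C)C(C)=C)C[C@H](CC=C(C)C)[C@@]2(CO2)CCC=C(C)C | intermediate
20 | O-methyl oxocarbenium triflate at C9 of 21 (configuration as in 22) | C=C(C)[C@H](CC=C(C)C)C[C@@]12C[C@H](CC=C(C)C)[C@](CO[Si](C)(C)C)(CCC=C(C)C)[C@@H](CC=C1OC)C2=[O+]C.[O-]S(=O)(=O)C(F)(F)F | intermediate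
21 | trimethylsilyl ether of 22 | C=C(C)[C@H](CC=C(C)C)C[C@@]12C[C@H](CC=C(C)C)[C@](CO[Si](C)(C)C)(CCC=C(C)C)[C@@H](CC=C1OC)C2=O | intermediate
22 | 8-(hydroxymethyl)-4-methoxy-8-homoprenyl-7-prenyl-5-Lav-bicyclo[3.3.1]non-3-en-9-one; C1–H bridgehead, C7 prenyl equatorial (exo, away from ring A), C8 homoprenyl axial (cis to the C7 prenyl) and CH2OH equatorial, absolute configuration as in 33 | C=C(C)[C@H](CC=C(C)C)C[C@@]12C[C@H](CC=C(C)C)[C@](CO)(CCC=C(C)C)[C@@H](CC=C1OC)C2=O | intermediate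
23 | 8-formyl analogue of 22 (same configuration) | C=C(C)[C@H](CC=C(C)C)C[C@@]12C[C@H](CC=C(C)C)[C@](C=O)(CCC=C(C)C)[C@@H](CC=C1OC)C2=O | intermediate
24 | N-(tert-butyldimethylsilyl)hydrazone of 23 | C=C(C)[C@H](CC=C(C)C)C[C@@]12C[C@H](CC=C(C)C)[C@](C=NN[Si](C)(C)C(C)(C)C)(CCC=C(C)C)[C@@H](CC=C1OC)C2=O | intermediate
25 | 4-methoxy-8-methyl-8-homoprenyl-7-prenyl-5-Lav-bicyclo[3.3.1]non-3-en-9-one; C8 methyl equatorial, homoprenyl axial (cis to C7 prenyl), configuration as in 33 | C=C(C)[C@H](CC=C(C)C)C[C@@]12C[C@H](CC=C(C)C)[C@](C)(CCC=C(C)C)[C@@H](CC=C1OC)C2=O | intermediate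
26 | 4-methoxy-8-methyl-8-homoprenyl-7-prenyl-5-Lav-bicyclo[3.3.1]non-3-ene-2,9-dione (configuration as in 33, C1–H) | C=C(C)[C@H](CC=C(C)C)C[C@@]12C[C@H](CC=C(C)C)[C@](C)(CCC=C(C)C)[C@@H](C(=O)C=C1OC)C2=O | intermediate
27 | C1 bridgehead lithium derivative of 26 | [Li+].C=C(C)[C@H](CC=C(C)C)C[C@@]12C[C@H](CC=C(C)C)[C@](C)(CCC=C(C)C)[C-](C(=O)C=C1OC)C2=O | intermediate
28 | 4-methoxy-8-methyl-8-homoprenyl-1,7-diprenyl-5-Lav-bicyclo[3.3.1]non-3-ene-2,9-dione (configuration as in 33) | C=C(C)[C@H](CC=C(C)C)C[C@@]12C[C@H](CC=C(C)C)[C@](C)(CCC=C(C)C)[C@@](CC=C(C)C)(C(=O)C=C1OC)C2=O | intermediate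
29 | 3,4-diacetoxybenzoic acid | CC(=O)Oc1ccc(C(=O)O)cc1OC(C)=O | starting material
30 | 3,4-diacetoxybenzoyl chloride | CC(=O)Oc1ccc(C(Cl)=O)cc1OC(C)=O | intermediate
31 | 3-lithio derivative of 28 | C=C(C)[C@H](CC=C(C)C)C[C@@]12C[C@H](CC=C(C)C)[C@](C)(CCC=C(C)C)[C@@](CC=C(C)C)(C(=O)C([Li])=C1OC)C2=O | intermediate
32 | 3-(3,4-diacetoxybenzoyl)-4-methoxy-8-methyl-8-homoprenyl-1,7-diprenyl-5-Lav-bicyclo[3.3.1]non-3-ene-2,9-dione (configuration as in 33) | C=C(C)[C@H](CC=C(C)C)C[C@@]12C[C@H](CC=C(C)C)[C@](C)(CCC=C(C)C)[C@@](CC=C(C)C)(C(=O)C(C(=O)c3ccc(OC(C)=O)c(OC(C)=O)c3)=C1OC)C2=O | intermediate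
33 | (1R,5R,7S,8S)-3-(3,4-dihydroxybenzoyl)-4-hydroxy-8-methyl-8-(4-methylpent-3-en-1-yl)-1,7-bis(3-methylbut-2-en-1-yl)-5-[(2R)-5-methyl-2-(prop-1-en-2-yl)hex-4-en-1-yl]bicyclo[3.3.1]non-3-ene-2,9-dione (CNP0241026.2) | C=C(C)[C@H](CC=C(C)C)C[C@@]12C[C@H](CC=C(C)C)[C@](C)(CCC=C(C)C)[C@@](CC=C(C)C)(C(=O)C(C(=O)c3ccc(O)c(O)c3)=C1O)C2=O | target

**Totals**
Total step count: 17. Longest linear sequence: 13 steps (1–4, 8–14, 16, 17).

**Three steps most likely to fail**

Step 10 (key cyclisation). A 2,2-disubstituted epoxide can rearrange to an aldehyde (Meinwald) or eliminate under TMSOTf before the enol ether attacks, and group selection rests on a chair transition state in which the leaving C–O bond is eclipsed with the equatorial prenyl group. The fallback sets out from 19 and returns at 26. Bis-allylic oxidation of 19 with pyridinium dichromate (C5H5NH)2Cr2O7 and t-BuOOH gives the cross-conjugated 4,4-dialkyl-3,5-dimethoxycyclohexa-2,5-dienone F4. Its acid-stable vinylogous ester allows the epoxide to be opened under hydrogen-bond or Brønsted activation (hexafluoroisopropanol, or catalytic BF3·OEt2) by the enone α-carbon, the polarity used in formic-acid cationic cyclisations of dearomatised acylphloroglucinol methyl ethers, to give the bicyclic hydroxymethyl vinylogous ester F5. Dess–Martin oxidation gives aldehyde F6, and Wolff–Kishner reduction through its N-silyl hydrazone F7 (as in steps 11 and 12) gives 26, which also removes the need for step 13.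

Step 9 (quaternary carbon). The SN2 reaction of a hindered tertiary carbanion with a β-branched iodide that carries a free epoxide may lose to E2 or to attack at the epoxide CH2. The fallback sets out from 15 (with 14 and 8) and returns at 19. Diene 15 is lithiated and alkylated first with the hindered iodide 14, while C6 is still secondary, to give 6-{(2S)-5-methyl-2-[(2R)-2-(4-methylpent-3-en-1-yl)oxiran-2-yl]hex-4-en-1-yl}-1,5-dimethoxycyclohexa-1,4-diene F1. Its 6-lithio derivative F2 is then quenched with (S)-lavandulyl trifluoromethanesulfonate F3, made from 8 with Tf2O and 2,6-di-tert-butylpyridine at −78 °C and used at once. The quaternary centre is thus closed by the other C–C bond, with the less hindered and far more reactive electrophile.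

Step 13 (allylic oxidation). Several other allylic C–H bonds (the prenyl CH2 groups and the tertiary allylic C–H of Lav) may compete with C2. The fallback sets out from 25 and returns at 26 by a polar sequence. Mild acid hydrolysis of the enol ether (oxalic acid on wet silica) gives the 4,9-diketone F8. Dehydrogenation with IBX gives the C2=C3 enone F9. Nucleophilic epoxidation (t-BuOOH, DBU) gives the 2,3-epoxy ketone F10. Isomerisation of the epoxy ketone with Pd(PPh3)4 and dppe gives the 2,4,9-trione F11. O-methylation with Me3SiCHN2 then gives 26, which is separated from its 2-methoxy regioisomer.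

**Further compounds**
F1 | step 9 | 6-{(2S)-5-methyl-2-[(2R)-2-(4-methylpent-3-en-1-yl)oxiran-2-yl]hex-4-en-1-yl}-1,5-dimethoxycyclohexa-1,4-diene | COC1=CCC=C(OC)C1C[C@H](CC=C(C)C)[C@@]2(CO2)CCC=C(C)C
F2 | step 9 | 6-lithio derivative of F1 | [Li+].COC1=CCC=C(OC)[C-]1C[C@H](CC=C(C)C)[C@@]2(CO2)CCC=C(C)C
F3 | step 9 | (S)-lavandulyl trifluoromethanesulfonate | O=S(=O)(OC[C@@H](CC=C(C)C)C(C)=C)C(F)(F)F
F4 | step 10 | 4-Lav-4-{(2S)-5-methyl-2-[(2R)-2-(4-methylpent-3-en-1-yl)oxiran-2-yl]hex-4-en-1-yl}-3,5-dimethoxycyclohexa-2,5-dien-1-one | COC1=CC(=O)C=C(OC)C1(C[C@@H](CC=C(C)C)C(C)=C)C[C@H](CC=C(C)C)[C@@]2(CO2)CCC=C(C)C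
F5 | step 10 | 8-(hydroxymethyl)-4-methoxy-8-homoprenyl-7-prenyl-5-Lav-bicyclo[3.3.1]non-3-ene-2,9-dione (configuration as in 22) | C=C(C)[C@H](CC=C(C)C)C[C@@]12C[C@H](CC=C(C)C)[C@](CO)(CCC=C(C)C)[C@@H](C(=O)C=C1OC)C2=O
F6 | step 10 | 8-formyl analogue of F5 | C=C(C)[C@H](CC=C(C)C)C[C@@]12C[C@H](CC=C(C)C)[C@](C=O)(CCC=C(C)C)[C@@H](C(=O)C=C1OC)C2=O
F7 | step 10 | N-(tert-butyldimethylsilyl)hydrazone of F6 | C=C(C)[C@H](CC=C(C)C)C[C@@]12C[C@H](CC=C(C)C)[C@](C=NN[Si](C)(C)C(C)(C)C)(CCC=C(C)C)[C@@H](C(=O)C=C1OC)C2=O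
F8 | step 13 | 8-methyl-8-homoprenyl-7-prenyl-5-Lav-bicyclo[3.3.1]nonane-4,9-dione (configuration as in 25) | C=C(C)[C@H](CC=C(C)C)C[C@@]12C[C@H](CC=C(C)C)[C@](C)(CCC=C(C)C)[C@@H](CCC1=O)C2=O
F9 | step 13 | 8-methyl-8-homoprenyl-7-prenyl-5-Lav-bicyclo[3.3.1]non-2-ene-4,9-dione | C=C(C)[C@H](CC=C(C)C)C[C@@]12C[C@H](CC=C(C)C)[C@](C)(CCC=C(C)C)[C@@H](C=CC1=O)C2=O
F10 | step 13 | 2,3-epoxy-8-methyl-8-homoprenyl-7-prenyl-5-Lav-bicyclo[3.3.1]nonane-4,9-dione (epoxide on the exo face) | C=C(C)[C@H](CC=C(C)C)C[C@@]12C[C@H](CC=C(C)C)[C@](C)(CCC=C(C)C)[C@@H](C3OC3C1=O)C2=O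
F11 | step 13 | 8-methyl-8-homoprenyl-7-prenyl-5-Lav-bicyclo[3.3.1]nonane-2,4,9-trione | C=C(C)[C@H](CC=C(C)C)C[C@@]12C[C@H](CC=C(C)C)[C@](C)(CCC=C(C)C)[C@@H](C(=O)CC1=O)C2=O
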